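Pick the flask by reckoning what each one makes once it has started working.

| flask | starting material | precatalyst | impurity | temperature | remark | time |
|---|---|---|---|---|---|---|
| eta | 0.050 M | 0.91 µM | 0.12 µM | −10 °C | run made earlier |  |
| zeta | 0.075 M | 0.91 µM | 0.12 µM | 25 °C | run made earlier |  |
| summer | 0.10 M | 0.91 µM | 0.12 µM | 55 °C |  | 4.0 d |
| dusk | 0.10 M | 0.91 µM | 0.12 µM | 25 °C |  | 4.0 d |
| dawn | 0.10 M | 0.91 µM | 0.12 µM | −5 °C |  | 4.0 d |

- eta (time / d: product / %, starting material / %): 12.0: 0, 99.4; 25.0: 0.9, 100.1; 30.0: 0, 101.7; 50.0: 0, 100.6; 60.0: 0.3, 99.6
- zeta (time / d: product / %, starting material / %): 0.833: 0.7, 98.1; 1.67: 12.2, 87.1; 3.00: 38.5, 60.5; 6.00: 96.5, 4.0; 12.0: 98.9, 0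

(each reading ± 1 percentage point)



- the best flask by amount of product, in percent of the starting material charged; "all alike" if 1.5 percentage points covers them all (summer / dusk / dawn / all alike)
- amount of product at the end, in percent of the starting material charged, summer
- amount of product at the end, in percent of the starting material charged, dusk
- amount of product at the end, in percent of the starting material charged, dawn

In the zeta run, product hardly appears at first; then it climbs steadily. From 1.67 d to 3.00 d it gains 0.0148 M/d. Call this the working rate: the concentration of product made per day once the flask has started. The next stretch gives 0.0145 M/d, although starting material falls from 60.5 % to 4.0 %. The two averages are close, but matching averages do not show an order in starting material, so take the straight line as a reading of the zeta run.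

Running the line back to zero product gives a lag, or induction period, of 1.05 d. Dusk has the same temperature and the same precatalyst and impurity charges as zeta. If you assume it keeps both the rate and the lag, it makes 43.7 % in 4.0 d.

The eta run shows no product beyond the scatter in 60.0 d, so read its lag as longer than that. Now assume rates double for every 10 degrees. Dawn is warmer than eta by a factor of 1.41 in rate, so its lag is still at least 42.4 d, far beyond 4.0 d. You therefore expect no product from dawn.

The forecast names summer as best, with 98 % (75 % to 100 %) there, 44 % (33 % to 56 %) in dusk and 0 % (0 % to 1.5 %) in dawn. Its dusk and dawn agree with the reckoning above. For summer it argues that “induction lasts only hours and turnover is roughly ten times faster”. Its 98 % is what rates doubled for every 10 degrees give from the zeta run.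

The flasks give 10.1 % in summer, 47.7 % in dusk and 0 % in dawn, so the best is dusk, and the forecast's summer stands 88 percentage points too high. Summer held 10.1 % product at 2.00 d and 10.1 % at 4.00 d, with free enzyme at 0 % and unfolded enzyme at 86.8 % of the catalyst charged. At the working rate, summer's whole product equals 0.683 d of work, less than the 2.95 d reckoned for dusk.

    free enzyme → unfolded enzyme (k = 1.45 × 10⁻⁷ /s, Ea = 192 kJ/mol)
    starting material + free enzyme → product + free enzyme, rate k2*[starting material]*[free enzyme]/(1 + ([starting material]/Km2) + ([starting material]/Ksi2)^2) (22.1 mM, 0.0568 M, k = 30.9 /M/s, Ea = 49.0 kJ/mol)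
    precatalyst → free enzyme (k = 5.23 × 10⁻⁶ /s, Ea = 111 kJ/mol)
    free enzyme + impurity → spent catalyst (k = 13400 /M/s, Ea = 35.0 kJ/mol)
    (constants at 25 °C)

Take dawn repeated at 20 °C: dividing the working rate by 1.41 gives 0.0105 M/d, and multiplying the lag by the same factor gives 1.49 d, so you expect 26.3 %. The computed flask gives 16.7 %, less than that reckoning.

All runs were generated by integration with made-up constants.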